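Take a small charge, the autumn run, and follow one molecule of starting material, asking at each stretch of the run what chance per hour it has of becoming target; that chance is the pseudo-first-order constant, and it can be held against other charges.

| setting | autumn | noon | midnight | teal | green | violet |
|---|---|---|---|---|---|---|
| starting material | 0.038 M | 0.081 M | 0.28 M | 0.030 M | 0.080 M | 0.25 M |
| second substrate | 0.083 M | 0.083 M | 0.083 M | 0.0830 M | 0.0830 M | 0.0830 M |
| free catalyst | 83 µM | 83 µM | 83 µM | 83 µM | 83 µM | 83 µM |
| added ligand | 90 µM | 90 µM | 90 µM | 90 µM | 90 µM | 90 µM |
| remark | run made earlier | run made earlier | run made earlier |  |  |  |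
| time |  |  |  | 40 h | 40 h | 40 h |

| autumn: time / h | autumn: target / % | noon: time / h | noon: target / % | midnight: time / h | midnight: target / % |
|---|---|---|---|---|---|
| 2.00 | 5.2 | 2.00 | 5.1 | 2.00 | 3.6 |
| 5.00 | 10.4 | 5.00 | 9.9 | 5.00 | 10.0 |
| 10.0 | 18.3 | 10.0 | 17.9 | 10.0 | 18.5 |
| 15.0 | 28.0 | 15.0 | 28.6 | 15.0 | 24.8 |
| 20.0 | 39.5 | 20.0 | 36.2 | 20.0 | 32.9 |

(readings scatter by 1 percentage point)

- the numbers in the tables scatter by 1 percentage point (one standard deviation)
- "hardly changes" means that all values lie within two and a half points (for a concentration: within two and a half percent of the largest)

* amount of target at the end, in percent of the starting material charged for teal, green, violet, in this order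
* how that number moves from the first to the last of them (falls all the way / rises, then falls / rises all the way / hardly changes / falls, then rises)

Read the tables column against column, starting with the autumn run. Define the late hazard as the share of the starting material still present that turns to target per hour between 10.0 h and 20.0 h, which for autumn is 0.0300 h⁻¹, and set it against the early hazard over the first 10.0 h, which is 0.0202 h⁻¹, so the molecule's chance grew as the autumn run went on. Go on to noon, where 0.0197 h⁻¹ early becomes 0.0252 h⁻¹ late, a smaller rise than in autumn. Then read midnight, with 0.0205 h⁻¹ early and 0.0194 h⁻¹ late, remembering that each reading scatters by 1 percentage point. The early hazards of autumn and midnight agree, so look for the effect of the charge in the late column.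

Carry each run's remainder at 20.0 h forward to 40 h at its own late hazard, with autumn standing in for teal, noon for green and midnight for violet. My reckoning then gives 66.8%, 61.5% and 54.5%.

The forecast says 60%, 57% and 52%, a row that falls all the way, and it rests that fall on the readings at 20.0 h falling with charge, which it takes to suggest “a mild drag at high loading”; my row has the same shape but stands higher at each point.

The flask gives 71.7%, 67.9% and 59.2%, a row that falls all the way.

    catalyst intermediate B → free catalyst + second product (k = 1.20 min⁻¹)
    free catalyst + added ligand ⇌ idle complex, settled at all times (K = 7600 M⁻¹)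
    second substrate + free catalyst ⇌ catalyst intermediate B (K = 35.0 M⁻¹, k = 680 M⁻¹ min⁻¹)
    catalyst intermediate A ⇌ free catalyst + target (K = 0.110 M, k = 31.0 min⁻¹)
    starting material + free catalyst ⇌ catalyst intermediate A (K = 930 M⁻¹, k = 16.0 M⁻¹ min⁻¹)

In teal, from 20.0 h to 40.0 h, second substrate went from 29.4% to 4.27% of its charge while free catalyst rose from 40.6% to 54.8% of the catalyst charged, and the hazard over those hours, reckoned from the starting material left, came to 0.0385 h⁻¹, above the 0.0300 h⁻¹ carried from autumn. In violet over the same hours second substrate went from 35.6% to 10.8% while catalyst intermediate A grew from 25.2% to 42.8% of the catalyst charged and free catalyst stood at 29.3%, then 30.6%, and the hazard was 0.0240 h⁻¹, above the 0.0194 h⁻¹ carried from midnight.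

(All runs were generated by integration with made-up constants; the scatter is artificial.)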